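Over 3.0 h, five flasks start from the same charge of substrate and differ in enzyme, and the question is how what was formed divides between target and isomer of the product.

    substrate + enzyme → target + enzyme, rate k1*[substrate]*[enzyme]/(1 + ([substrate]/Km1) + ([substrate]/Ksi1)^2) (Km1 = 1.7 mM, Ksi1 = 29 mM, k1 = 34000 /M/min)
    target ⇌ isomer of the product (K2 = 0.41, k2 = 0.022 /min)
    enzyme → spent catalyst (k3 = 3.6 × 10⁻⁶ /min)

| flask | substrate | enzyme | time |
|---|---|---|---|
| south | 0.050 M | 0.60 µM | 3.0 h |
| east | 0.050 M | 1.2 µM | 3.0 h |
| south-east | 0.050 M | 2.5 µM | 3.0 h |
| west | 0.050 M | 5.0 µM | 3.0 h |
| north | 0.050 M | 10 µM | 3.0 h |

- share of target in all that became target or isomer of the product for south, east, south-east, west, north, in this order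
- how that number moves from the first to the last of them (falls, then rises / hardly changes / rises, then falls / rises all the way / falls all the way)

- "hardly changes" means that all values lie within two and a half points (for a concentration: within two and a half percent of the largest)
- run time (south): 3.0 h

I begin with the concentration that gives the rate its order. At the start, c(substrate) = 0.050 M stands far above 1.7 mM, so the first step is pseudo-zero-order in substrate. At half the charge, the rate law gives 1.01 times the starting rate. Enzyme lost over the run comes to 0.0648 % of the charge, so I hold enzyme constant and treat the first step as a steady feed into target. In south, that feed is 30.6 µM/min, and it scales with enzyme.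

The isomerisation has a relaxation time, the inverse of its forward and backward rate constants added, 13.2 min. Its equilibrium share of target is 70.9 %. Under a steady feed, c(isomer of the product) stands where equilibrium would put it if the formed total were smaller by what was fed during one relaxation time. The share is therefore the equilibrium share, plus the remaining share times relaxation time over elapsed time, and the feed cancels. Because the run is far longer than the relaxation time, this gives 73.1 % for south, east and south-east.

In north, the feed would use up the substrate in 98.2 min, sooner than the end, so I expect the equilibrium share there. In west, with 5.0 µM of enzyme, the feed would last 196 min, close to the end, and my reckoning stops short of that flask. The span of 2.2 percentage points lies inside the margin, so I expect the share to be one that hardly changes.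

The forecast gives 73.06 %, 73.06 %, 73.07 %, 72.85 % and 70.93 %, and says hardly changes, with the “total spread is about 2.1 points”, where my span is 2.2 points.

The flasks give 73.1 %, 73.1 %, 73.1 %, 72.9 % and 70.9 %, so the share hardly changes. In north, c(substrate) falls under 2.00 % of its charge at 1.68 h, which leaves 79.3 min, or 6.01 relaxation times. For south-east at half the run, 1.50 h, the relaxation time gives a share of 75.2 %. That flask then holds target at 17.3 % and isomer of the product at 5.72 %, a share of 75.2 %.

(The numbers stand for no real mixture; the flask was simulated.)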